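**Plan** (ring locants O1, O2, C3 (acetic acid arm), C4, C5; side chain C1'–C12')

- Cuts: CO2H from its methyl ester; the diene at C10'–C11' (alkenylboronate + (E)-β-bromostyrene) and at C9'=C10' (terminal alkene + vinylboronate); the ring at C4–C5 and O2–C3; the chain ketone at its C4–CH3 and C3=C4 bonds.
- Enabling feature: in ring O1–O2–C3–C4–C5, C5 (CH3, C1', O1) is a masked ketone carbon, so C5=O1(+)–O2–SiEt3 is a three-atom electrophile. C4H2–C3(CH3)(CH2CO2Me) is the retron of a 1,1-disubstituted alkene whose tertiary C3 cation is trapped by O2.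
- Forward: enone by cross-metathesis, conjugate methylation, ketal, peroxyketal, O-silylation, then a (3+2) annulation that makes the only saturated ring and both quaternary carbons at once. The phenyldiene is added afterwards (it would compete for the peroxycarbenium ion), then saponification.
- Stereochemistry: C2' from ligand-controlled copper-catalysed conjugate addition; C5 and C3 from a confined chiral counter-anion in the annulation; the (E,E)-diene from E-selective metathesis and stereoretentive coupling.

Key step: step 6

Assumption: the absolute sense of induction of the ligand in step 2 is taken as drawn; if a first run shows the opposite sense, the mirror-image ligand is used. In step 6, the enantiomer of the chiral acid that furnishes (3S,5R)-12, as shown by a first run, is the one used.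

**Step 1**
Reactants: 1 deca-1,9-diene; 2 but-3-en-2-one
Product: 3 (3E)-dodeca-3,11-dien-2-one
Conditions: 1 (4 equiv), second-generation Grubbs catalyst RuCl2(=CHPh)(PCy3)(H2IMes) (2 mol%), CH2Cl2, 40 °C
Reagents that add atoms: none
Why: Olefin cross-metathesis of an electron-poor enone with a terminal alkene is reliably E-selective, and the excess of the symmetrical diene 1 (recoverable by distillation) should limit double cross-metathesis.

**Step 2**
Reactants: 3 (3E)-dodeca-3,11-dien-2-one
Product: 5 (4R)-4-methyldodec-11-en-2-one, via bromomagnesium enolate 4 (not isolated)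
Conditions: MeMgBr (1.2 equiv), CuBr·SMe2 (5 mol%), JosiPhos ligand (R)-1-[(S)-2-(diphenylphosphino)ferrocenyl]ethyldicyclohexylphosphine (6 mol%), t-BuOMe, −75 °C; then 1 M HCl
Reagents that add atoms: methylmagnesium bromide, C[Mg]Br
Why: Copper-catalysed asymmetric conjugate addition of a Grignard reagent to an acyclic (E)-enone under ferrocenyl diphosphine control should deliver methyl to the Re face of C4, setting the (R) centre that becomes C2' of the side chain, while the isolated terminal alkene is inert.

**Step 3**
Reactants: 5 (4R)-4-methyldodec-11-en-2-one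
Product: 6 (4R)-2,2-dimethoxy-4-methyldodec-11-ene
Conditions: HC(OMe)3 (3 equiv), MeOH, p-TsOH·H2O (2 mol%), rt; Et3N quench
Reagents that add atoms: trimethyl orthoformate, COC(OC)OC; methanol, CO
Why: Acid-catalysed ketalisation driven by the orthoester as water scavenger; the β-stereocentre cannot epimerise and the alkene is untouched.

**Step 4**
Reactants: 6 (4R)-2,2-dimethoxy-4-methyldodec-11-ene
Product: 7 (4R)-2-hydroperoxy-2-methoxy-4-methyldodec-11-ene (both C2 epimers)
Conditions: anhydrous H2O2 in Et2O (2 equiv), PPTS (5 mol%), 0 °C; NaHCO3 quench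
Reagents that add atoms: hydrogen peroxide, OO
Why: Acid-catalysed perhydrolysis (transketalisation) of a dimethyl ketal through its oxocarbenium ion, with limited H2O2, weak acid and low temperature chosen to stop at the monoperoxyketal; the new ketal centre forms as both epimers, which does not matter because it is planarised in step 6.

**Step 5**
Reactants: 7 (4R)-2-hydroperoxy-2-methoxy-4-methyldodec-11-ene
Product: 8 triethyl{[(4R)-2-methoxy-4-methyldodec-11-en-2-yl]peroxy}silane (both C2 epimers)
Conditions: Et3SiCl (1.2 equiv), imidazole (1.5 equiv), DMF, 0 °C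
Reagents that add atoms: chlorotriethylsilane, CC[Si](Cl)(CC)CC
Why: O-silylation of a hydroperoxide under basic conditions leaves the acid-labile peroxyketal intact and installs the silyl group that is expelled in the ring closure.

**Step 6**
Reactants: 8 triethyl{[(4R)-2-methoxy-4-methyldodec-11-en-2-yl]peroxy}silane; 9 methyl 3-methylbut-3-enoate
Product: 12 methyl 2-[(3S,5R)-3,5-dimethyl-5-[(2R)-2-methyldec-9-en-1-yl]-1,2-dioxolan-3-yl]acetate, via peroxycarbenium ion 10 (not isolated), via tertiary carbocation 11 (not isolated)
Conditions: 9 (3 equiv), the appropriate IDPi acid enantiomer (confined BINOL-derived N,N'-bis(trifluoromethylsulfonyl) imidodiphosphorimidate with 3,3'-aryl groups, 5 mol%), toluene, −78 → −40 °C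
Reagents that add atoms: none
Why: Proposed new method: the chiral acid HX* (after the first turnover its silyl form Et3Si–X*) removes the methoxy group of 8 to give the ion pair of peroxycarbenium ion 10 and the confined anion X*−, the CH2 terminus of 9 adds to C5 to make the C4–C5 bond and tertiary cation 11 at C3, the silylated peroxy oxygen collapses onto C3, and Et3Si+ leaves as Et3SiOMe so that the acid turns over. The closest known reaction types are the SnCl4-promoted (3+2) annulation of triethylsilyl peroxyketals with alkenes, which gives 1,2-dioxolanes without absolute control, and imidodiphosphorimidate-catalysed additions of π-nucleophiles to oxocarbenium ions of methyl alkyl ketones. The 1,2-dioxolane is closed in a stepwise polar (3+2) fashion, intermolecular C–C bond formation first and then five-membered ring closure by attack of O2 on the C3 cation. C5 is fixed in the C–C bond-forming step, where the anion pocket has to tell CH3 from CH2CH(CH3)R on the planar C5=O1(+) unit and leave one face open to 9, the chain stereocentre β to C5 being too remote to override the catalyst. C3 is fixed in the ring closure, where the ion-paired envelope transition state should place CH2CO2Me on the face opposite to the larger C5 arm, so that the two CH2 arms end up trans. The step also needs chemoselection for the 1,1-disubstituted alkene of 9 over the monosubstituted alkene of 8 and Markovnikov regiochemistry, both secured by the tertiary cation that only 9 can form, and it needs the absence of better π-nucleophiles, which is why the phenyldiene is not yet present.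

**Step 7**
Reactants: 12 methyl 2-[(3S,5R)-3,5-dimethyl-5-[(2R)-2-methyldec-9-en-1-yl]-1,2-dioxolan-3-yl]acetate; 13 4,4,5,5-tetramethyl-2-vinyl-1,3,2-dioxaborolane
Product: 14 methyl 2-[(3S,5R)-3,5-dimethyl-5-[(2R,9E)-2-methyl-10-(4,4,5,5-tetramethyl-1,3,2-dioxaborolan-2-yl)dec-9-en-1-yl]-1,2-dioxolan-3-yl]acetate
Conditions: 13 (3 equiv), second-generation Grubbs catalyst RuCl2(=CHPh)(PCy3)(H2IMes) (5 mol%), CH2Cl2, 40 °C
Reagents that add atoms: none
Why: Cross-metathesis of a terminal alkene with vinylboronic acid pinacol ester is an E-selective reaction type, and a ditertiary dialkyl peroxide without O–H or α-hydrogen should tolerate the ruthenium carbene.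

**Step 8**
Reactants: 14 methyl 2-[(3S,5R)-3,5-dimethyl-5-[(2R,9E)-2-methyl-10-(4,4,5,5-tetramethyl-1,3,2-dioxaborolan-2-yl)dec-9-en-1-yl]-1,2-dioxolan-3-yl]acetate; 15 (E)-(2-bromoethenyl)benzene
Product: 16 methyl 2-[(3S,5R)-3,5-dimethyl-5-[(2R,9E,11E)-2-methyl-12-phenyldodeca-9,11-dien-1-yl]-1,2-dioxolan-3-yl]acetate
Conditions: 15 (1.2 equiv), Pd(PPh3)4 (5 mol%), K3PO4 (3 equiv), THF/H2O, 50 °C, degassed
Reagents that add atoms: none
Why: Suzuki–Miyaura coupling of an (E)-alkenylboronate with an (E)-alkenyl bromide (oxidative addition to zerovalent palladium, transmetalation, reductive elimination) proceeds with retention at both partners and should give the (E,E)-diene, the hindered ditertiary peroxide being a poor substrate for phosphine or palladium reduction at this temperature.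

**Step 9**
Reactants: 16 methyl 2-[(3S,5R)-3,5-dimethyl-5-[(2R,9E,11E)-2-methyl-12-phenyldodeca-9,11-dien-1-yl]-1,2-dioxolan-3-yl]acetate
Product: 18 2-[(3S,5R)-3,5-dimethyl-5-[(2R,9E,11E)-2-methyl-12-phenyldodeca-9,11-dien-1-yl]-1,2-dioxolan-3-yl]acetic acid, via lithium carboxylate 17 (not isolated)
Conditions: LiOH·H2O (3 equiv), THF/H2O, 0 °C → rt; then 1 M HCl to pH 3, 0 °C
Reagents that add atoms: lithium hydroxide, [Li+].[OH-]
Why: Saponification of the methyl ester followed by mild acidification; C3 and C5 carry no hydrogen, so Kornblum–DeLaMare fragmentation is impossible, and low temperature with short exposure should limit retro-oxa-Michael opening through the ester enolate.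

**Compound list**

1 | deca-1,9-diene | C=CCCCCCCC=C | starting material
2 | but-3-en-2-one | CC(=O)C=C | starting material
3 | (3E)-dodeca-3,11-dien-2-one | CC(=O)/C=C/CCCCCCC=C | intermediate
4 | bromomagnesium enolate of (4R)-4-methyldodec-11-en-2-one | C[C@H](CCCCCCC=C)C=C(C)O[Mg]Br | intermediate (not isolated)
5 | (4R)-4-methyldodec-11-en-2-one | C[C@H](CCCCCCC=C)CC(C)=O | intermediate
6 | (4R)-2,2-dimethoxy-4-methyldodec-11-ene | C[C@H](CCCCCCC=C)CC(C)(OC)OC | intermediate
7 | (4R)-2-hydroperoxy-2-methoxy-4-methyldodec-11-ene (both C2 epimers) | C[C@H](CCCCCCC=C)CC(C)(OC)OO | intermediate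
8 | triethyl{[(4R)-2-methoxy-4-methyldodec-11-en-2-yl]peroxy}silane (both C2 epimers) | C[C@H](CCCCCCC=C)CC(C)(OC)OO[Si](CC)(CC)CC | intermediate
9 | methyl 3-methylbut-3-enoate | C=C(C)CC(=O)OC | starting material
10 | triethylsilylperoxycarbenium ion derived from 8 (chiral anion not drawn) | C[C@H](CCCCCCC=C)CC(C)=[O+]O[Si](CC)(CC)CC | intermediate (not isolated)
11 | C3 tertiary carbocation after C4–C5 bond formation (chiral anion not drawn) | C[C@H](CCCCCCC=C)C[C@@](C)(OO[Si](CC)(CC)CC)C[C+](C)CC(=O)OC | intermediate (not isolated)
12 | methyl 2-[(3S,5R)-3,5-dimethyl-5-[(2R)-2-methyldec-9-en-1-yl]-1,2-dioxolan-3-yl]acetate | C[C@H](CCCCCCC=C)C[C@]1(C)C[C@@](C)(CC(=O)OC)OO1 | intermediate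
13 | 4,4,5,5-tetramethyl-2-vinyl-1,3,2-dioxaborolane | C=CB1OC(C)(C)C(C)(C)O1 | starting material
14 | methyl 2-[(3S,5R)-3,5-dimethyl-5-[(2R,9E)-2-methyl-10-(4,4,5,5-tetramethyl-1,3,2-dioxaborolan-2-yl)dec-9-en-1-yl]-1,2-dioxolan-3-yl]acetate | C[C@H](CCCCCC/C=C/B1OC(C)(C)C(C)(C)O1)C[C@]1(C)C[C@@](C)(CC(=O)OC)OO1 | intermediate
15 | (E)-(2-bromoethenyl)benzene | Br/C=C/c1ccccc1 | starting material
16 | methyl 2-[(3S,5R)-3,5-dimethyl-5-[(2R,9E,11E)-2-methyl-12-phenyldodeca-9,11-dien-1-yl]-1,2-dioxolan-3-yl]acetate | C[C@H](CCCCCC/C=C/C=C/c1ccccc1)C[C@]1(C)C[C@@](C)(CC(=O)OC)OO1 | intermediate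
17 | lithium 2-[(3S,5R)-3,5-dimethyl-5-[(2R,9E,11E)-2-methyl-12-phenyldodeca-9,11-dien-1-yl]-1,2-dioxolan-3-yl]acetate | C[C@H](CCCCCC/C=C/C=C/c1ccccc1)C[C@]1(C)C[C@@](C)(CC(=O)[O-])OO1.[Li+] | intermediate (not isolated)
18 | 2-[(3S,5R)-3,5-dimethyl-5-[(2R,9E,11E)-2-methyl-12-phenyldodeca-9,11-dien-1-yl]-1,2-dioxolan-3-yl]acetic acid | C[C@H](CCCCCC/C=C/C=C/c1ccccc1)C[C@]1(C)C[C@@](C)(CC(=O)O)OO1 | target

**Total steps:** 9. **Longest linear sequence:** 9 steps (1 and 2 to 18).

**Steps most likely to fail**

Step 6 (proposed new method). The chiral anion may fail to discriminate the faces of the peroxycarbenium ion (C5) or to bias the ring closure (C3), or silyl transfer may stall the turnover. The fallback sets out from 8 and uses known chemistry in a stepwise way. Hosomi–Sakurai allylation of the peroxycarbenium ion with methyl 3-[(trimethylsilyl)methyl]but-3-enoate (Me3SiOTf cat., CH2Cl2, −78 °C) should give methyl (7R)-5,7-dimethyl-3-methylidene-5-[(triethylsilyl)peroxy]pentadec-14-enoate F1. HF·pyridine in THF should free the tertiary hydroperoxide methyl (7R)-5-hydroperoxy-5,7-dimethyl-3-methylidenepentadec-14-enoate F2. Base (Et2NH or catalytic DBU in CF3CH2OH) should move the double bond into conjugation, giving methyl (7R)-5-hydroperoxy-3,5,7-trimethylpentadeca-2,14-dienoate F3, which closes in the same flask by 5-exo oxa-Michael addition to the dioxolane ester. This route has no absolute control at C5 and only thermodynamic control at C3, so the (3S,5R,2'R) isomer is separated by preparative HPLC and unwanted C3 epimers are re-equilibrated under the same basic conditions. The fallback comes back to the route at 12.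

Step 4. Exchange may run on to the geminal dihydroperoxide or revert to the ketone through adventitious water. The fallback sets out from 6: loss of methanol with Me3SiOTf/i-Pr2NEt (CH2Cl2, 0 °C) should give the methyl enol ether (4R)-2-methoxy-4-methyldodeca-1,11-diene F4, together with its 2-ene regioisomers, which converge. Acid-catalysed Markovnikov addition of anhydrous H2O2 (PPTS cat., Et2O, 0 °C) then adds across the enol ether instead of exchanging at a ketal. The fallback comes back at 7.

Step 8. The basic aqueous palladium conditions may erode the diene geometry, reduce the O–O bond through phosphine or palladium, or open the ring through the ester enolate. The fallback sets out from 12 and bypasses both boron steps. Ozonolysis of its only C=C (O3, CH2Cl2, −78 °C; Me2S) should give methyl 2-[(3S,5R)-3,5-dimethyl-5-[(2R)-2-methyl-9-oxononyl]-1,2-dioxolan-3-yl]acetate F5. Horner–Wadsworth–Emmons olefination with the preformed lithium anion of diethyl [(2E)-3-phenylprop-2-en-1-yl]phosphonate (LiHMDS, THF, −78 → 0 °C) should then build the (E,E)-diene in one C–C bond-forming event. The fallback comes back at 16.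

**Further compounds**

F1 | step 6 | methyl (7R)-5,7-dimethyl-3-methylidene-5-[(triethylsilyl)peroxy]pentadec-14-enoate (both C5 epimers) | C[C@H](CCCCCCC=C)CC(C)(OO[Si](CC)(CC)CC)CC(=C)CC(=O)OC
F2 | step 6 | methyl (7R)-5-hydroperoxy-5,7-dimethyl-3-methylidenepentadec-14-enoate (both C5 epimers) | C[C@H](CCCCCCC=C)CC(C)(OO)CC(=C)CC(=O)OC
F3 | step 6 | methyl (7R)-5-hydroperoxy-3,5,7-trimethylpentadeca-2,14-dienoate (E/Z, both C5 epimers, not isolated) | C[C@H](CCCCCCC=C)CC(C)(OO)CC(C)=CC(=O)OC
F4 | step 4 | (4R)-2-methoxy-4-methyldodeca-1,11-diene | C[C@H](CCCCCCC=C)CC(=C)OC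
F5 | step 8 | methyl 2-[(3S,5R)-3,5-dimethyl-5-[(2R)-2-methyl-9-oxononyl]-1,2-dioxolan-3-yl]acetate | C[C@H](CCCCCCC=O)C[C@]1(C)C[C@@](C)(CC(=O)OC)OO1
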